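**Assumption:** all numbered starting materials (including both enantiomers of benzyl glycidyl ether) are treated as purchasable. Side-chain atoms use lignan numbering: C7 = ArCH, C8 = CH(CH2OH), C9 = CH2OH; flavone B-ring positions are primed. The target is the trans-(7R,8R) benzodioxane.

## Retrosynthetic overview

1. Palstatin ⇒ open the dioxane at C7–O5′. The last step is a dehydrogenative p-quinone-methide cyclization of a "seco" flavone that already carries C8 (proposed new step; sets C7 trans to C8).
2. Seco flavone ⇒ pyranone ring from a 2′-hydroxychalcone (I2/DMSO) ⇒ Claisen–Schmidt condensation of a dibenzyl phloroacetophenone with a B-ring aldehyde.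
3. B-ring aldehyde ⇒ C8–O4′ aryl ether by Mitsunobu inversion (5-bromovanillin + an (R)-1-aryl-3-benzyloxypropan-2-ol); Br → OH by borylation/oxidation.
4. (R)-Alcohol ⇒ syringyl Grignard + benzyl (R)-glycidyl ether (C8 from the chiral pool).
5. Ring order: aromatic rings are bought; the pyranone ring is formed first and the 1,4-dioxane ring last.

## Route

**Step 1**
Reactants: 1, 4-bromo-2,6-dimethoxyphenol; 2, benzyl bromide
Product: 3, 2-(benzyloxy)-5-bromo-1,3-dimethoxybenzene
Conditions: BnBr, K2CO3, DMF, 60 °C
Reagents that add atoms: benzyl bromide (2), BrCc1ccccc1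
Why: Williamson etherification masks the syringyl phenol so the aryl Grignard can be formed.

**Step 2**
Reactants: 3; 4, benzyl (R)-glycidyl ether
Product: 5, (R)-1-(benzyloxy)-3-[4-(benzyloxy)-3,5-dimethoxyphenyl]propan-2-ol
Conditions: 3, Mg, LiCl, THF, rt → ArMgBr; then CuI (10 mol%), 4, −30 → 0 °C
Reagents that add atoms: none
Why: Cu-catalysed Grignard opening of the terminal epoxide occurs at the CH2 carbon, so the stereocentre of 4 is untouched and becomes C8 (R-carbinol).

**Step 3**
Reactants: 5; 6, 5-bromovanillin (3-bromo-4-hydroxy-5-methoxybenzaldehyde)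
Product: 7, 4-{[(S)-1-(benzyloxy)-3-(4-(benzyloxy)-3,5-dimethoxyphenyl)propan-2-yl]oxy}-3-bromo-5-methoxybenzaldehyde
Conditions: PPh3, DIAD, THF, 0 °C → rt
Reagents that add atoms: none
Why: Mitsunobu etherification with the acidic para-formyl phenol proceeds by SN2 inversion at C8 (R → S), fixing the C8–O4′ bond and the C8 configuration of the target; the only phenol present guarantees regiochemistry.

**Step 4**
Reactants: 7; 8, bis(pinacolato)diboron
Product: 9, the 3-(pinacolboryl) analogue of 7
Conditions: Pd(dppf)Cl2 (5 mol%), KOAc, 1,4-dioxane, 90 °C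
Reagents that add atoms: bis(pinacolato)diboron (8), CC1(C)OB(OC1(C)C)B1OC(C)(C)C(C)(C)O1
Why: Miyaura borylation of the aryl bromide tolerates the aldehyde and benzyl ethers and does not touch C8.

**Step 5**
Reactants: 9
Product: 10, 4-{[(S)-1-(benzyloxy)-3-(4-(benzyloxy)-3,5-dimethoxyphenyl)propan-2-yl]oxy}-3-hydroxy-5-methoxybenzaldehyde
Conditions: NaBO3·4H2O, THF/H2O, rt
Reagents that add atoms: sodium perborate (one O), [Na+].[Na+].O[B-]1(O)OO[B-](O)(O)OO1
Why: Mild boronate oxidation (1,2-aryl shift from B to O) gives the 5′-phenol; the aldehyde is meta to the new OH and has no free o/p-hydroxyl, so Dakin oxidation is not expected.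

**Step 6**
Reactants: 10; 2, benzyl bromide
Product: 11, 3-(benzyloxy)-4-{[(S)-1-(benzyloxy)-3-(4-(benzyloxy)-3,5-dimethoxyphenyl)propan-2-yl]oxy}-5-methoxybenzaldehyde
Conditions: BnBr, K2CO3, DMF, rt → 50 °C
Reagents that add atoms: benzyl bromide (2), BrCc1ccccc1
Why: Williamson benzylation protects the 5′-OH for the basic aldol and the oxidative flavone closure.

**Step 7**
Reactants: 12, 2′,4′,6′-trihydroxyacetophenone; 2, benzyl bromide
Product: 13, 1-[2,4-bis(benzyloxy)-6-hydroxyphenyl]ethan-1-one
Conditions: BnBr (2.1 equiv), K2CO3, DMF, rt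
Reagents that add atoms: benzyl bromide (2), BrCc1ccccc1
Why: Selective O-alkylation leaves one ortho OH, which is deactivated by hydrogen bonding to the ketone and is needed later as the pyranone oxygen.

**Step 8**
Reactants: 11; 13
Product: 14, (E)-2′-hydroxychalcone: 1-[2,4-bis(benzyloxy)-6-hydroxyphenyl]-3-{3-(benzyloxy)-4-[((S)-1-(benzyloxy)-3-(4-(benzyloxy)-3,5-dimethoxyphenyl)propan-2-yl)oxy]-5-methoxyphenyl}prop-2-en-1-one
Conditions: KOH (50% aq.), EtOH/THF, rt, 48 h
Reagents that add atoms: none
Why: Claisen–Schmidt condensation of a non-enolisable aldehyde gives the E-enone; C8 has no acidifying group and cannot epimerise.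

**Step 9**
Reactants: 14
Product: 15, 5,7-bis(benzyloxy)-2-{3-(benzyloxy)-4-[((S)-1-(benzyloxy)-3-(4-(benzyloxy)-3,5-dimethoxyphenyl)propan-2-yl)oxy]-5-methoxyphenyl}-4H-chromen-4-one
Conditions: I2 (10 mol%), DMSO, 130 °C
Reagents that add atoms: none
Why: I2/DMSO oxidative cyclization (oxa-Michael to the flavanone, then iodination/elimination) forms the pyranone ring; benzyl ethers are stable to it.

**Step 10**
Reactants: 15
Product: 16, "seco-palstatin": 5,7-dihydroxy-2-{3-hydroxy-4-[((S)-1-hydroxy-3-(4-hydroxy-3,5-dimethoxyphenyl)propan-2-yl)oxy]-5-methoxyphenyl}-4H-chromen-4-one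
Conditions: H2 (1 atm), Pd(OH)2/C, THF/MeOH, rt, monitored
Reagents that add atoms: none
Why: Global hydrogenolysis removes all five benzyl ethers; the C8–OAr bond is not benzylic, and the flavone C2=C3 bond normally survives these conditions.

**Step 11**
Reactants: 16
Product: 17, palstatin: 5,7-dihydroxy-2-[(2R,3R)-3-(4-hydroxy-3,5-dimethoxyphenyl)-2-(hydroxymethyl)-8-methoxy-2,3-dihydro-1,4-benzodioxin-6-yl]-4H-chromen-4-one
Conditions: Ag2O (1.2 equiv), acetone/toluene, 4 Å MS, rt, dark
Reagents that add atoms: none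
Why: Proposed new method: a dehydrogenative benzylic C(sp3)–H/phenol O–H cyclization, in which Ag2O oxidises the most electron-rich phenol (the 4-alkyl-2,6-dimethoxyphenol, whose blocked ortho positions prevent radical dimerisation) to the p-quinone methide at C7, and the neighbouring 5′-OH adds 1,6 to C7 to close the dioxane; C8 directs a half-chair with aryl and CH2OH pseudo-equatorial (a cis isomer can reopen through the same quinone methide), giving the trans-(7R,8R) ring; the closest known reactions are the Ag2O/Ag2CO3 biomimetic coupling of catechols with coniferyl or sinapyl alcohol (same quinone-methide ring closure) and the oxidation of 4-alkyl-2,6-disubstituted phenols to p-quinone methides.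

## Compound list

1 | 4-bromo-2,6-dimethoxyphenol | COc1cc(Br)cc(OC)c1O | starting material
2 | benzyl bromide | BrCc1ccccc1 | starting material
3 | 2-(benzyloxy)-5-bromo-1,3-dimethoxybenzene | COc1cc(Br)cc(OC)c1OCc1ccccc1 | intermediate
4 | benzyl (R)-glycidyl ether | C1O[C@H]1COCc1ccccc1 | starting material
5 | (R)-1-(benzyloxy)-3-[4-(benzyloxy)-3,5-dimethoxyphenyl]propan-2-ol | COc1cc(C[C@@H](O)COCc2ccccc2)cc(OC)c1OCc1ccccc1 | intermediate
6 | 5-bromovanillin | COc1cc(C=O)cc(Br)c1O | starting material
7 | (S)-aryl ether bromo-aldehyde | COc1cc(C[C@H](Oc2c(Br)cc(C=O)cc2OC)COCc2ccccc2)cc(OC)c1OCc1ccccc1 | intermediate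
8 | bis(pinacolato)diboron | CC1(C)OB(OC1(C)C)B1OC(C)(C)C(C)(C)O1 | starting material
9 | (S)-aryl ether pinacolboronate aldehyde | COc1cc(C[C@H](Oc2c(B3OC(C)(C)C(C)(C)O3)cc(C=O)cc2OC)COCc2ccccc2)cc(OC)c1OCc1ccccc1 | intermediate
10 | (S)-aryl ether 3-hydroxy aldehyde | COc1cc(C[C@H](Oc2c(O)cc(C=O)cc2OC)COCc2ccccc2)cc(OC)c1OCc1ccccc1 | intermediate
11 | (S)-aryl ether 3-benzyloxy aldehyde | COc1cc(C[C@H](Oc2c(OCc3ccccc3)cc(C=O)cc2OC)COCc2ccccc2)cc(OC)c1OCc1ccccc1 | intermediate
12 | 2′,4′,6′-trihydroxyacetophenone | CC(=O)c1c(O)cc(O)cc1O | starting material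
13 | 1-[2,4-bis(benzyloxy)-6-hydroxyphenyl]ethan-1-one | CC(=O)c1c(O)cc(OCc2ccccc2)cc1OCc1ccccc1 | intermediate
14 | (E)-2′-hydroxychalcone, pentabenzyl | COc1cc(C[C@H](Oc2c(OCc3ccccc3)cc(/C=C/C(=O)c3c(O)cc(OCc4ccccc4)cc3OCc3ccccc3)cc2OC)COCc2ccccc2)cc(OC)c1OCc1ccccc1 | intermediate
15 | pentabenzyl seco-flavone | COc1cc(C[C@H](Oc2c(OCc3ccccc3)cc(-c3cc(=O)c4c(OCc5ccccc5)cc(OCc5ccccc5)cc4o3)cc2OC)COCc2ccccc2)cc(OC)c1OCc1ccccc1 | intermediate
16 | seco-palstatin | COc1cc(C[C@H](Oc2c(O)cc(-c3cc(=O)c4c(O)cc(O)cc4o3)cc2OC)CO)cc(OC)c1O | intermediate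
17 | palstatin | COc1cc([C@H]2Oc3cc(-c4cc(=O)c5c(O)cc(O)cc5o4)cc(OC)c3O[C@@H]2CO)cc(OC)c1O | target

## Summary

**Total steps:** 11
**Longest linear sequence:** 10 (steps 1–6, 8–11; step 7 is the side branch)

**Three steps most likely to fail**

1. **Step 11 (proposed new dehydrogenative cyclization).** Risks are tautomerisation of the quinone methide to the enol ether (loss of C8), intermolecular phenol coupling and over-oxidation. Fallback (known chemistry): put the C7 oxygen in from the start.
   - Run an Evans syn-aldol (Bu2BOTf, iPr2NEt) of the (S)-4-benzyloxazolidinone aryloxyacetimide of the B-ring phenol (aldehyde masked as its acetal) with 4-(benzyloxy)-3,5-dimethoxybenzaldehyde, then cleave with LiBH4.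
   - Carry the resulting 7,9-diol through the same flavone construction.
   - Close the dioxane by the established acid-promoted (TsOH or BF3·OEt2) cyclization of the 7-carbinol, which gives the trans-benzodioxane under C8 control.

2. **Step 3 (Mitsunobu of a secondary alcohol with a 2,6-disubstituted phenol).** Risks are slow coupling and elimination to the styrene. Fallback: form C8–O by SN2 on an activated electrophile.
   - Open methyl (R)-glycidate with the same aryl cuprate to give the methyl (R)-3-aryl-lactate.
   - Convert it to the triflate and displace with the potassium phenoxide of 5-bromovanillin dimethyl acetal (inversion).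
   - Reduce the ester (LiBH4), benzylate the primary alcohol and unmask the aldehyde to rejoin the route at 7.

3. **Step 10 (five-fold hydrogenolysis).** Risks are reduction of the flavone C2=C3 bond and slow cleavage of the alkyl benzyl ether. Fallback: change the protecting-group plan to MOM ethers on all phenols and a TBS ether on C9–OH (from commercial TBS (R)-glycidyl ether), and unmask 16 with HCl/MeOH instead of hydrogenation.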